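**Retrosynthetic overview**
1. Last bond C4–C5: an intramolecular Nozaki–Hiyama–Kishi addition of a 1-iodoethenyl furanone to a C5 aldehyde closes the ten-membered carbocycle and creates the C4(=CH2)–C5(OH) unit.
2. C6–C7: CrCl2-mediated Barbier allylation of TBSOCH2CHO with a 3-(bromomethyl)butenolide sets C6 and C7 and unveils the α-methylene lactone; the butenolide comes from ring-closing metathesis of the C8 allylic 2-(bromomethyl)acrylate; the angelate goes on O6 before ring closure.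
3. Furanone: gold-catalysed cyclisation of an α'-hydroxy diynone (C1 aldehyde + lithium diynide); the spare alkyne becomes the 1-iodoethenyl group by hydrostannation and iodination.
4. Stereocenters: C10 by Sharpless epoxidation of methallyl alcohol (first stereocenter), C8 by ketoreductase reduction of a TMS-ynone, C6/C7 relayed from C8, C5 in the ring closure.
5. Ring order: furanone, then butenolide/α-methylene lactone, then the ten-membered carbocycle.

Assumption: atoms carry germacrane-type locants (C1 ketone, C2=C3 enol ether, C4=C15H2, C5–OH, C6–OAng, C7, C8–O lactone, C9H2, C10 bearing C14H3, C11=C13H2, C12 lactone C=O); in these locants the target is 5S,6S,7R,8S,10R.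

**Route**

Step 1
Reactants: 1 2-methylprop-2-en-1-ol
Product: 2 (S)-2-methylglycidol
Conditions: Ti(OiPr)4 (5 mol %), L-(+)-diethyl tartrate (6 mol %), t-BuOOH, 4 Å MS, CH2Cl2, −20 °C
Reagents that add atoms: tert-butyl hydroperoxide, CC(C)(C)OO
Why: Katsuki–Sharpless asymmetric epoxidation, in which the titanium–tartrate catalyst epoxidises one enantiotopic face of the achiral allylic alcohol and so creates the first stereocenter (future C10, S at this stage, about 95% ee).

Step 2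
Reactants: 2 (S)-2-methylglycidol; 3 vinylmagnesium bromide
Product: 4 (2R)-2-methylpent-4-ene-1,2-diol
Conditions: 3 (3 equiv), CuI (10 mol %), THF, −30 → 0 °C
Reagents that add atoms: none
Why: copper-catalysed Grignard opening of the epoxide by SN2 attack at its unsubstituted CH2 (the first equivalent of 3 only deprotonates the OH), which leaves the quaternary center untouched and turns it into the tertiary carbinol.

Step 3
Reactants: 4 (2R)-2-methylpent-4-ene-1,2-diol
Product: 5 (4R)-2,2,4-trimethyl-4-(prop-2-en-1-yl)-1,3-dioxolane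
Conditions: Me2C(OMe)2, PPTS (cat.), CH2Cl2, rt
Reagents that add atoms: 2,2-dimethoxypropane, COC(C)(C)OC
Why: acid-catalysed transacetalisation ties the primary and tertiary hydroxyls into one acetonide so that the chain end can be elaborated.

Step 4
Reactants: 5 (4R)-2,2,4-trimethyl-4-(prop-2-en-1-yl)-1,3-dioxolane
Product: 7 2-[(4R)-2,2,4-trimethyl-1,3-dioxolan-4-yl]acetaldehyde, via secondary ozonide 6 (not isolated)
Conditions: O3, CH2Cl2, −78 °C; then PPh3, −78 °C → rt
Reagents that add atoms: ozone, [O-][O+]=O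
Why: ozonolysis with reductive work-up cleaves the terminal alkene to the aldehyde (future C8) without touching the acetal.

Step 5
Reactants: 7 2-[(4R)-2,2,4-trimethyl-1,3-dioxolan-4-yl]acetaldehyde; 8 ethynyl(trimethyl)silane
Product: 10 1-[(4R)-2,2,4-trimethyl-1,3-dioxolan-4-yl]-4-(trimethylsilyl)but-3-yn-2-ol (C2 epimers), via lithium (trimethylsilyl)acetylide 9 (not isolated)
Conditions: 8, n-BuLi, THF, −78 °C; then 7, −78 → −40 °C
Reagents that add atoms: none
Why: 1,2-addition of the lithium acetylide brings in C7, and the carbinol configuration does not matter because it is erased in step 6.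

Step 6
Reactants: 10 1-[(4R)-2,2,4-trimethyl-1,3-dioxolan-4-yl]-4-(trimethylsilyl)but-3-yn-2-ol (C2 epimers)
Product: 11 1-[(4R)-2,2,4-trimethyl-1,3-dioxolan-4-yl]-4-(trimethylsilyl)but-3-yn-2-one
Conditions: Dess–Martin periodinane, CH2Cl2, 0 °C → rt
Reagents that add atoms: none
Why: Dess–Martin oxidation of the propargylic alcohol gives the prochiral ynone that serves as the enzyme substrate.

Step 7
Reactants: 11 1-[(4R)-2,2,4-trimethyl-1,3-dioxolan-4-yl]-4-(trimethylsilyl)but-3-yn-2-one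
Product: 12 (2S)-1-[(4R)-2,2,4-trimethyl-1,3-dioxolan-4-yl]-4-(trimethylsilyl)but-3-yn-2-ol
Conditions: (S)-selective ketoreductase (NADPH-dependent), NADP+ (cat.), i-PrOH (10 vol %), phosphate buffer pH 7, 30 °C
Reagents that add atoms: none
Why: enzymatic asymmetric ketone reduction in which the ketoreductase delivers hydride from NADPH (recycled by i-PrOH) to one carbonyl face under catalyst control and sets C8 as S, the minor diastereomer arising from residual (4S) material being removed here by chromatography.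

Step 8
Reactants: 12 (2S)-1-[(4R)-2,2,4-trimethyl-1,3-dioxolan-4-yl]-4-(trimethylsilyl)but-3-yn-2-ol
Product: 13 (2S)-1-[(4R)-2,2,4-trimethyl-1,3-dioxolan-4-yl]but-3-yn-2-ol
Conditions: K2CO3 (0.2 equiv), MeOH, 0 °C → rt
Reagents that add atoms: none
Why: base-catalysed methanolysis of the alkynyl C–Si bond frees the terminal alkyne without affecting C8.

Step 9
Reactants: 13 (2S)-1-[(4R)-2,2,4-trimethyl-1,3-dioxolan-4-yl]but-3-yn-2-ol
Product: 14 (2S)-1-[(4R)-2,2,4-trimethyl-1,3-dioxolan-4-yl]but-3-en-2-ol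
Conditions: H2 (1 atm), Pd/CaCO3 poisoned with Pb(OAc)2, quinoline, EtOAc, rt
Reagents that add atoms: none
Why: Lindlar-type semihydrogenation stops at the alkene and gives the vinyl carbinol needed for the later ring-closing metathesis.

Step 10
Reactants: 14 (2S)-1-[(4R)-2,2,4-trimethyl-1,3-dioxolan-4-yl]but-3-en-2-ol
Product: 15 (4R)-4-{(2S)-2-[(4-methoxyphenyl)methoxy]but-3-en-1-yl}-2,2,4-trimethyl-1,3-dioxolane
Conditions: NaH, 4-MeOC6H4CH2Cl, Bu4NI (cat.), THF/DMF, 0 °C → rt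
Reagents that add atoms: 4-methoxybenzyl chloride, COc1ccc(CCl)cc1
Why: Williamson etherification protects O8 as a PMB ether that survives acid, organolithium and oxidation steps and can later be removed oxidatively.

Step 11
Reactants: 15 (4R)-4-{(2S)-2-[(4-methoxyphenyl)methoxy]but-3-en-1-yl}-2,2,4-trimethyl-1,3-dioxolane
Product: 16 (2R,4S)-4-[(4-methoxyphenyl)methoxy]-2-methylhex-5-ene-1,2-diol
Conditions: AcOH/H2O (4:1), 40 °C
Reagents that add atoms: none
Why: mild acetal hydrolysis removes the acetonide while the PMB ether is stable.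

Step 12
Reactants: 16 (2R,4S)-4-[(4-methoxyphenyl)methoxy]-2-methylhex-5-ene-1,2-diol
Product: 17 (2R,4S)-2-hydroxy-4-[(4-methoxyphenyl)methoxy]-2-methylhex-5-enal
Conditions: TEMPO (10 mol %), PhI(OAc)2, CH2Cl2, rt
Reagents that add atoms: none
Why: TEMPO/PhI(OAc)2 oxidation is selective for the primary alcohol and cannot oxidise the tertiary one, giving the α-hydroxy aldehyde (future C1).

Step 13
Reactants: 17 (2R,4S)-2-hydroxy-4-[(4-methoxyphenyl)methoxy]-2-methylhex-5-enal; 18 1,4-bis(trimethylsilyl)buta-1,3-diyne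
Product: 20 (6R,8S)-8-[(4-methoxyphenyl)methoxy]-6-methyl-1-(trimethylsilyl)dec-9-ene-1,3-diyne-5,6-diol (C5 epimers), via lithium (trimethylsilyl)butadiynide 19 (not isolated)
Conditions: 18 (3 equiv), MeLi·LiBr, THF, −78 °C → rt; then 17, −78 → −20 °C
Reagents that add atoms: none
Why: 1,2-addition of the lithium diynide (one equivalent is spent on the free OH) installs C2, C3, C4 and C15, and the new carbinol center is oxidised away in step 14.

Step 14
Reactants: 20 (6R,8S)-8-[(4-methoxyphenyl)methoxy]-6-methyl-1-(trimethylsilyl)dec-9-ene-1,3-diyne-5,6-diol (C5 epimers)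
Product: 21 (6R,8S)-6-hydroxy-8-[(4-methoxyphenyl)methoxy]-6-methyl-1-(trimethylsilyl)dec-9-ene-1,3-diyn-5-one
Conditions: IBX, DMSO, rt
Reagents that add atoms: none
Why: IBX oxidises the secondary propargylic alcohol of the 1,2-diol without C–C cleavage and leaves the tertiary OH, giving the α'-hydroxy ynone.

Step 15
Reactants: 21 (6R,8S)-6-hydroxy-8-[(4-methoxyphenyl)methoxy]-6-methyl-1-(trimethylsilyl)dec-9-ene-1,3-diyn-5-one
Product: 22 (2R)-2-{(2S)-2-[(4-methoxyphenyl)methoxy]but-3-en-1-yl}-2-methyl-5-[(trimethylsilyl)ethynyl]furan-3(2H)-one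
Conditions: Ph3PAuNTf2 (3 mol %), toluene, rt
Reagents that add atoms: none
Why: gold-catalysed 5-endo-dig cycloisomerisation (intramolecular oxa-Michael addition of the tertiary OH to the activated ynone) builds the 3(2H)-furanone, and the quaternary C10 cannot epimerise.

Step 16
Reactants: 22 (2R)-2-{(2S)-2-[(4-methoxyphenyl)methoxy]but-3-en-1-yl}-2-methyl-5-[(trimethylsilyl)ethynyl]furan-3(2H)-one
Product: 23 (2R)-5-ethynyl-2-{(2S)-2-[(4-methoxyphenyl)methoxy]but-3-en-1-yl}-2-methylfuran-3(2H)-one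
Conditions: Bu4NF, AcOH (1:1), THF, 0 °C
Reagents that add atoms: none
Why: buffered fluoride cleaves the alkynyl C–Si bond without exposing the base-sensitive furanone to alkoxide.

Step 17
Reactants: 23 (2R)-5-ethynyl-2-{(2S)-2-[(4-methoxyphenyl)methoxy]but-3-en-1-yl}-2-methylfuran-3(2H)-one
Product: 24 (2R)-2-{(2S)-2-[(4-methoxyphenyl)methoxy]but-3-en-1-yl}-2-methyl-5-[1-(tributylstannyl)ethenyl]furan-3(2H)-one
Conditions: Bu3SnH, PdCl2(PPh3)2 (3 mol %), THF, 0 °C
Reagents that add atoms: tributyltin hydride, CCCC[SnH](CCCC)CCCC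
Why: palladium-catalysed syn-hydrostannation places tin on the internal carbon of the acceptor-substituted terminal alkyne, giving the 1,1-disubstituted alkenylstannane at the future C4.

Step 18
Reactants: 24 (2R)-2-{(2S)-2-[(4-methoxyphenyl)methoxy]but-3-en-1-yl}-2-methyl-5-[1-(tributylstannyl)ethenyl]furan-3(2H)-one
Product: 25 (2R)-5-(1-iodoethenyl)-2-{(2S)-2-[(4-methoxyphenyl)methoxy]but-3-en-1-yl}-2-methylfuran-3(2H)-one
Conditions: I2, CH2Cl2, 0 °C
Reagents that add atoms: iodine, II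
Why: iododestannylation (ipso substitution of the C–Sn bond) gives the 1-iodoalkene needed for the Nozaki–Hiyama–Kishi reaction.

Step 19
Reactants: 25 (2R)-5-(1-iodoethenyl)-2-{(2S)-2-[(4-methoxyphenyl)methoxy]but-3-en-1-yl}-2-methylfuran-3(2H)-one
Product: 26 (2R)-2-[(2S)-2-hydroxybut-3-en-1-yl]-5-(1-iodoethenyl)-2-methylfuran-3(2H)-one
Conditions: DDQ, CH2Cl2/pH 7 buffer (10:1), 0 °C → rt
Reagents that add atoms: none
Why: oxidative PMB cleavage with DDQ is neutral and leaves the iodo-diene and the furanone intact.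

Step 20
Reactants: 26 (2R)-2-[(2S)-2-hydroxybut-3-en-1-yl]-5-(1-iodoethenyl)-2-methylfuran-3(2H)-one; 27 2-(bromomethyl)prop-2-enoic acid
Product: 28 (2S)-1-[(2R)-5-(1-iodoethenyl)-2-methyl-3-oxo-2,3-dihydrofuran-2-yl]but-3-en-2-yl 2-(bromomethyl)prop-2-enoate
Conditions: 27, DCC, DMAP (5 mol %), CH2Cl2, 0 °C
Reagents that add atoms: none
Why: Steglich esterification acylates O8 with retention at C8 and installs the C11–C13 unit.

Step 21
Reactants: 28 (2S)-1-[(2R)-5-(1-iodoethenyl)-2-methyl-3-oxo-2,3-dihydrofuran-2-yl]but-3-en-2-yl 2-(bromomethyl)prop-2-enoate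
Product: 29 (5S)-3-(bromomethyl)-5-{[(2R)-5-(1-iodoethenyl)-2-methyl-3-oxo-2,3-dihydrofuran-2-yl]methyl}furan-2(5H)-one
Conditions: second-generation Grubbs catalyst RuCl2(=CHPh)(H2IMes)(PCy3) (5 mol %), CH2Cl2, 40 °C
Reagents that add atoms: none
Why: ring-closing metathesis between the vinyl group and the acrylate alkene forms the butenolide with loss of ethene, while the allylic bromide and the hindered iodoalkene are spectators.

Step 22
Reactants: 29 (5S)-3-(bromomethyl)-5-{[(2R)-5-(1-iodoethenyl)-2-methyl-3-oxo-2,3-dihydrofuran-2-yl]methyl}furan-2(5H)-one; 30 (tert-butyldimethylsilyloxy)acetaldehyde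
Product: 32 (4S,5S)-4-[(1S)-2-(tert-butyldimethylsilyloxy)-1-hydroxyethyl]-5-{[(2R)-5-(1-iodoethenyl)-2-methyl-3-oxo-2,3-dihydrofuran-2-yl]methyl}-3-methylideneoxolan-2-one, via allylchromium dichloride 31 (not isolated)
Conditions: CrCl2 (3 equiv, nickel-free), 30 (1.5 equiv), THF, 0 °C → rt
Reagents that add atoms: none
Why: Nozaki–Hiyama (Barbier-type) allylation in which the allylchromium attacks through C7 on the butenolide face anti to the C8 substituent (trans-lactone) and a chair Zimmerman–Traxler transition state with the aldehyde substituent equatorial on the ring-locked E-allyl unit fixes C6 as S, the C–I bond being inert without nickel.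

Step 23
Reactants: 32 (4S,5S)-4-[(1S)-2-(tert-butyldimethylsilyloxy)-1-hydroxyethyl]-5-{[(2R)-5-(1-iodoethenyl)-2-methyl-3-oxo-2,3-dihydrofuran-2-yl]methyl}-3-methylideneoxolan-2-one; 33 angelic acid
Product: 35 (1S)-2-(tert-butyldimethylsilyloxy)-1-[(2S,3R)-2-{[(2R)-5-(1-iodoethenyl)-2-methyl-3-oxo-2,3-dihydrofuran-2-yl]methyl}-4-methylidene-5-oxooxolan-3-yl]ethyl (2Z)-2-methylbut-2-enoate, via angelic 2,4,6-trichlorobenzoic anhydride 34 (not isolated)
Conditions: 33, 2,4,6-Cl3C6H2COCl, Et3N, toluene, rt; then 32, toluene, 75 °C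
Reagents that add atoms: none
Why: Yamaguchi-type mixed-anhydride esterification run without DMAP acylates O6 with retention and avoids isomerisation of the angelate to the tiglate.

Step 24
Reactants: 35 (1S)-2-(tert-butyldimethylsilyloxy)-1-[(2S,3R)-2-{[(2R)-5-(1-iodoethenyl)-2-methyl-3-oxo-2,3-dihydrofuran-2-yl]methyl}-4-methylidene-5-oxooxolan-3-yl]ethyl (2Z)-2-methylbut-2-enoate
Product: 36 (1S)-2-hydroxy-1-[(2S,3R)-2-{[(2R)-5-(1-iodoethenyl)-2-methyl-3-oxo-2,3-dihydrofuran-2-yl]methyl}-4-methylidene-5-oxooxolan-3-yl]ethyl (2Z)-2-methylbut-2-enoate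
Conditions: HF·pyridine, pyridine, THF, 0 °C → rt
Reagents that add atoms: none
Why: acidic fluoride desilylation frees the primary alcohol without base, so the neighbouring angelate does not migrate.

Step 25
Reactants: 36 (1S)-2-hydroxy-1-[(2S,3R)-2-{[(2R)-5-(1-iodoethenyl)-2-methyl-3-oxo-2,3-dihydrofuran-2-yl]methyl}-4-methylidene-5-oxooxolan-3-yl]ethyl (2Z)-2-methylbut-2-enoate
Product: 37 (1S)-1-[(2S,3R)-2-{[(2R)-5-(1-iodoethenyl)-2-methyl-3-oxo-2,3-dihydrofuran-2-yl]methyl}-4-methylidene-5-oxooxolan-3-yl]-2-oxoethyl (2Z)-2-methylbut-2-enoate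
Conditions: Dess–Martin periodinane, pyridine, CH2Cl2, 0 °C
Reagents that add atoms: none
Why: buffered Dess–Martin oxidation gives the α-acyloxy aldehyde (C5) without epimerising C6, and the crude aldehyde is used at once.

Step 26
Reactants: 37 (1S)-1-[(2S,3R)-2-{[(2R)-5-(1-iodoethenyl)-2-methyl-3-oxo-2,3-dihydrofuran-2-yl]methyl}-4-methylidene-5-oxooxolan-3-yl]-2-oxoethyl (2Z)-2-methylbut-2-enoate
Product: 39 (5S,6S,7R,8S,10R)-6-angeloyloxy-5-hydroxy-1-oxo-3,10-epoxygermacra-2,4(15),11(13)-trien-12,8-olide (CNP0120053.1), via alkenylchromium dichloride 38 (not isolated)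
Conditions: CrCl2 (8 equiv), NiCl2 (0.1 equiv), DMSO, rt, 0.002 M, slow addition
Reagents that add atoms: none
Why: intramolecular Nozaki–Hiyama–Kishi reaction in which nickel-catalysed formation of the alkenylchromium and its addition to the aldehyde closes the ten-membered ring and forms the C4(=CH2)–C5(OH) unit, C5 being expected as S (syn to O6) from a chromium-bridged Cram-chelate arrangement held in the closing ring, with any 5-epimer removed by chromatography.

**Compound list**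
1 | 2-methylprop-2-en-1-ol (methallyl alcohol) | C=C(C)CO | starting material
2 | (S)-2-methylglycidol, [(2S)-2-methyloxiran-2-yl]methanol | C[C@]1(CO)CO1 | intermediate
3 | vinylmagnesium bromide | C=C[Mg]Br | starting material
4 | (2R)-2-methylpent-4-ene-1,2-diol | C=CC[C@@](C)(O)CO | intermediate
5 | (4R)-2,2,4-trimethyl-4-(prop-2-en-1-yl)-1,3-dioxolane | C=CC[C@]1(C)COC(C)(C)O1 | intermediate
6 | secondary ozonide, (4R)-2,2,4-trimethyl-4-(1,2,4-trioxolan-3-ylmethyl)-1,3-dioxolane | C1OC(C[C@]2(C)COC(C)(C)O2)OO1 | intermediate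
7 | 2-[(4R)-2,2,4-trimethyl-1,3-dioxolan-4-yl]acetaldehyde | O=CC[C@]1(C)COC(C)(C)O1 | intermediate
8 | ethynyl(trimethyl)silane | C#C[Si](C)(C)C | starting material
9 | lithium (trimethylsilyl)acetylide | [Li]C#C[Si](C)(C)C | intermediate
10 | 1-[(4R)-2,2,4-trimethyl-1,3-dioxolan-4-yl]-4-(trimethylsilyl)but-3-yn-2-ol (C2 epimers) | C[Si](C)(C)C#CC(O)C[C@]1(C)COC(C)(C)O1 | intermediate
11 | 1-[(4R)-2,2,4-trimethyl-1,3-dioxolan-4-yl]-4-(trimethylsilyl)but-3-yn-2-one | C[Si](C)(C)C#CC(=O)C[C@]1(C)COC(C)(C)O1 | intermediate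
12 | (2S)-1-[(4R)-2,2,4-trimethyl-1,3-dioxolan-4-yl]-4-(trimethylsilyl)but-3-yn-2-ol | C[Si](C)(C)C#C[C@@H](O)C[C@]1(C)COC(C)(C)O1 | intermediate
13 | (2S)-1-[(4R)-2,2,4-trimethyl-1,3-dioxolan-4-yl]but-3-yn-2-ol | C#C[C@@H](O)C[C@]1(C)COC(C)(C)O1 | intermediate
14 | (2S)-1-[(4R)-2,2,4-trimethyl-1,3-dioxolan-4-yl]but-3-en-2-ol | C=C[C@@H](O)C[C@]1(C)COC(C)(C)O1 | intermediate
15 | (4R)-4-{(2S)-2-[(4-methoxyphenyl)methoxy]but-3-en-1-yl}-2,2,4-trimethyl-1,3-dioxolane | C=C[C@@H](OCc1ccc(OC)cc1)C[C@]1(C)COC(C)(C)O1 | intermediate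
16 | (2R,4S)-4-[(4-methoxyphenyl)methoxy]-2-methylhex-5-ene-1,2-diol | C=C[C@@H](OCc1ccc(OC)cc1)C[C@@](C)(O)CO | intermediate
17 | (2R,4S)-2-hydroxy-4-[(4-methoxyphenyl)methoxy]-2-methylhex-5-enal | C=C[C@@H](OCc1ccc(OC)cc1)C[C@@](C)(O)C=O | intermediate
18 | 1,4-bis(trimethylsilyl)buta-1,3-diyne | C[Si](C)(C)C#CC#C[Si](C)(C)C | starting material
19 | lithium (trimethylsilyl)butadiynide | [Li]C#CC#C[Si](C)(C)C | intermediate
20 | (6R,8S)-8-[(4-methoxyphenyl)methoxy]-6-methyl-1-(trimethylsilyl)dec-9-ene-1,3-diyne-5,6-diol (C5 epimers) | C=C[C@@H](OCc1ccc(OC)cc1)C[C@@](C)(O)C(O)C#CC#C[Si](C)(C)C | intermediate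
21 | (6R,8S)-6-hydroxy-8-[(4-methoxyphenyl)methoxy]-6-methyl-1-(trimethylsilyl)dec-9-ene-1,3-diyn-5-one | C=C[C@@H](OCc1ccc(OC)cc1)C[C@@](C)(O)C(=O)C#CC#C[Si](C)(C)C | intermediate
22 | (2R)-2-{(2S)-2-[(4-methoxyphenyl)methoxy]but-3-en-1-yl}-2-methyl-5-[(trimethylsilyl)ethynyl]furan-3(2H)-one | C=C[C@@H](OCc1ccc(OC)cc1)C[C@@]1(C)OC(C#C[Si](C)(C)C)=CC1=O | intermediate
23 | (2R)-5-ethynyl-2-{(2S)-2-[(4-methoxyphenyl)methoxy]but-3-en-1-yl}-2-methylfuran-3(2H)-one | C=C[C@@H](OCc1ccc(OC)cc1)C[C@@]1(C)OC(C#C)=CC1=O | intermediate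
24 | (2R)-2-{(2S)-2-[(4-methoxyphenyl)methoxy]but-3-en-1-yl}-2-methyl-5-[1-(tributylstannyl)ethenyl]furan-3(2H)-one | C=C[C@@H](OCc1ccc(OC)cc1)C[C@@]1(C)OC(C(=C)[Sn](CCCC)(CCCC)CCCC)=CC1=O | intermediate
25 | (2R)-5-(1-iodoethenyl)-2-{(2S)-2-[(4-methoxyphenyl)methoxy]but-3-en-1-yl}-2-methylfuran-3(2H)-one | C=C[C@@H](OCc1ccc(OC)cc1)C[C@@]1(C)OC(C(=C)I)=CC1=O | intermediate
26 | (2R)-2-[(2S)-2-hydroxybut-3-en-1-yl]-5-(1-iodoethenyl)-2-methylfuran-3(2H)-one | C=C[C@@H](O)C[C@@]1(C)OC(C(=C)I)=CC1=O | intermediate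
27 | 2-(bromomethyl)prop-2-enoic acid | C=C(CBr)C(=O)O | starting material
28 | (2S)-1-[(2R)-5-(1-iodoethenyl)-2-methyl-3-oxo-2,3-dihydrofuran-2-yl]but-3-en-2-yl 2-(bromomethyl)prop-2-enoate | C=C[C@@H](OC(=O)C(=C)CBr)C[C@@]1(C)OC(C(=C)I)=CC1=O | intermediate
29 | (5S)-3-(bromomethyl)-5-{[(2R)-5-(1-iodoethenyl)-2-methyl-3-oxo-2,3-dihydrofuran-2-yl]methyl}furan-2(5H)-one | BrCC1=C[C@H](C[C@@]2(C)OC(C(=C)I)=CC2=O)OC1=O | intermediate
30 | (tert-butyldimethylsilyloxy)acetaldehyde | CC(C)(C)[Si](C)(C)OCC=O | starting material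
31 | allylchromium dichloride derived from 29 | Cl[Cr](Cl)CC1=C[C@H](C[C@@]2(C)OC(C(=C)I)=CC2=O)OC1=O | intermediate
32 | (4S,5S)-4-[(1S)-2-(tert-butyldimethylsilyloxy)-1-hydroxyethyl]-5-{[(2R)-5-(1-iodoethenyl)-2-methyl-3-oxo-2,3-dihydrofuran-2-yl]methyl}-3-methylideneoxolan-2-one | C=C1C(=O)O[C@@H](C[C@@]2(C)OC(C(=C)I)=CC2=O)[C@@H]1[C@H](O)CO[Si](C)(C)C(C)(C)C | intermediate
33 | angelic acid, (2Z)-2-methylbut-2-enoic acid | C/C=C(/C)C(=O)O | starting material
34 | angelic 2,4,6-trichlorobenzoic anhydride | C/C=C(/C)C(=O)OC(=O)c1c(Cl)cc(Cl)cc1Cl | intermediate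
35 | (1S)-2-(tert-butyldimethylsilyloxy)-1-[(2S,3R)-2-{[(2R)-5-(1-iodoethenyl)-2-methyl-3-oxo-2,3-dihydrofuran-2-yl]methyl}-4-methylidene-5-oxooxolan-3-yl]ethyl (2Z)-2-methylbut-2-enoate | C=C1C(=O)O[C@@H](C[C@@]2(C)OC(C(=C)I)=CC2=O)[C@@H]1[C@H](OC(=O)/C(C)=C\C)CO[Si](C)(C)C(C)(C)C | intermediate
36 | (1S)-2-hydroxy-1-[(2S,3R)-2-{[(2R)-5-(1-iodoethenyl)-2-methyl-3-oxo-2,3-dihydrofuran-2-yl]methyl}-4-methylidene-5-oxooxolan-3-yl]ethyl (2Z)-2-methylbut-2-enoate | C=C1C(=O)O[C@@H](C[C@@]2(C)OC(C(=C)I)=CC2=O)[C@@H]1[C@H](OC(=O)/C(C)=C\C)CO | intermediate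
37 | (1S)-1-[(2S,3R)-2-{[(2R)-5-(1-iodoethenyl)-2-methyl-3-oxo-2,3-dihydrofuran-2-yl]methyl}-4-methylidene-5-oxooxolan-3-yl]-2-oxoethyl (2Z)-2-methylbut-2-enoate | C=C1C(=O)O[C@@H](C[C@@]2(C)OC(C(=C)I)=CC2=O)[C@@H]1[C@H](OC(=O)/C(C)=C\C)C=O | intermediate
38 | alkenylchromium dichloride derived from 37 | C=C1C(=O)O[C@@H](C[C@@]2(C)OC(C(=C)[Cr](Cl)Cl)=CC2=O)[C@@H]1[C@H](OC(=O)/C(C)=C\C)C=O | intermediate
39 | (5S,6S,7R,8S,10R)-6-angeloyloxy-5-hydroxy-1-oxo-3,10-epoxygermacra-2,4(15),11(13)-trien-12,8-olide (CNP0120053.1) | C=C1C(=O)O[C@H]2C[C@@]3(C)OC(=CC3=O)C(=C)[C@H](O)[C@@H](OC(=O)/C(C)=C\C)[C@H]12 | target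

**Totals**
Total step count: 26. Longest linear sequence: 26 steps (1 to 39); all other inputs (3, 8, 18, 27, 30, 33) are used as purchased.

**Steps most likely to fail, with fallbacks**

Step 26 (macrocyclisation). The oxygen-bridged nine-membered ring is strained, and C5 is set only by the conformation of the closing ring; the stated 5S preference is an expectation, not a certainty. The fallback sets out from 37 and comes back at 39. The ring is closed as before, and C5 is then set in a separate, catalyst-controlled operation. The (5R)-epimer of 39, (5R,6S,7R,8S,10R)-6-angeloyloxy-5-hydroxy-1-oxo-3,10-epoxygermacra-2,4(15),11(13)-trien-12,8-olide F4, alone or mixed with 39, is oxidised with Dess–Martin periodinane (pyridine, CH2Cl2, 0 °C) to the C5 ketone, (6S,7R,8S,10R)-6-angeloyloxy-1,5-dioxo-3,10-epoxygermacra-2,4(15),11(13)-trien-12,8-olide F5. The enone carbonyl of F5 is then reduced with (S)-2-methyl-CBS-oxazaborolidine and catecholborane (toluene, −78 °C) to 39. The other catalyst enantiomer is used should the alkenyl/alkyl size ranking prove reversed.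

Step 7 (ketoreductase). The ynone 11 is bulky on both sides, and no enzyme of a screening panel may accept it with useful rate and selectivity. The fallback sets out from 7 and comes back at 14, bypassing steps 5 to 9. Vinylmagnesium bromide 3 is added to 7 (THF, −78 °C) to give 1-[(4R)-2,2,4-trimethyl-1,3-dioxolan-4-yl]but-3-en-2-ol F1 as a roughly 1:1 mixture of C2 epimers. A lipase (immobilised Candida antarctica lipase B, vinyl acetate, MTBE, 30 °C) then acylates only the (2S)-epimer (vinyl as the medium group, dioxolanylmethyl as the large group) to (2S)-1-[(4R)-2,2,4-trimethyl-1,3-dioxolan-4-yl]but-3-en-2-yl acetate F2. F2 is separated from the unreacted (2R)-alcohol and cleaved with K2CO3 in MeOH to 14.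

Step 22 (chromium allylation). The trans-lactone follows from steric approach, but the C6 configuration rests on the chair transition state and could come out inverted. The fallback sets out from 29 and comes back at 35. If the allylation of 29 with 30 gives mainly the C6 epimer (4S,5S)-4-[(1R)-2-(tert-butyldimethylsilyloxy)-1-hydroxyethyl]-5-{[(2R)-5-(1-iodoethenyl)-2-methyl-3-oxo-2,3-dihydrofuran-2-yl]methyl}-3-methylideneoxolan-2-one F3, C6 is set by substitution instead of by the C–C bond formation. Mitsunobu esterification of F3 with angelic acid 33 (PPh3, DIAD, toluene, 0 °C) forms the angelate with SN2 inversion at C6 and gives 35 directly.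

**Further compounds**
F1 | step 7 | 1-[(4R)-2,2,4-trimethyl-1,3-dioxolan-4-yl]but-3-en-2-ol (C2 epimers) | C=CC(O)C[C@]1(C)COC(C)(C)O1
F2 | step 7 | (2S)-1-[(4R)-2,2,4-trimethyl-1,3-dioxolan-4-yl]but-3-en-2-yl acetate | C=C[C@@H](OC(C)=O)C[C@]1(C)COC(C)(C)O1
F3 | step 22 | (4S,5S)-4-[(1R)-2-(tert-butyldimethylsilyloxy)-1-hydroxyethyl]-5-{[(2R)-5-(1-iodoethenyl)-2-methyl-3-oxo-2,3-dihydrofuran-2-yl]methyl}-3-methylideneoxolan-2-one | C=C1C(=O)O[C@@H](C[C@@]2(C)OC(C(=C)I)=CC2=O)[C@@H]1[C@@H](O)CO[Si](C)(C)C(C)(C)C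
F4 | step 26 | (5R,6S,7R,8S,10R)-6-angeloyloxy-5-hydroxy-1-oxo-3,10-epoxygermacra-2,4(15),11(13)-trien-12,8-olide | C=C1C(=O)O[C@H]2C[C@@]3(C)OC(=CC3=O)C(=C)[C@@H](O)[C@@H](OC(=O)/C(C)=C\C)[C@H]12
F5 | step 26 | (6S,7R,8S,10R)-6-angeloyloxy-1,5-dioxo-3,10-epoxygermacra-2,4(15),11(13)-trien-12,8-olide | C=C1C(=O)O[C@H]2C[C@@]3(C)OC(=CC3=O)C(=C)C(=O)[C@@H](OC(=O)/C(C)=C\C)[C@H]12
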